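(Readings and results stem from a simulated flask on assumed constants; noise was put on by code.)

1. Leftover first: at 40.0 min the midnight flask reads 38.2% target, so 61.8% of its charge stands elsewhere. Charge elsewhere over charge in target is then 1.62: this is the leftover ratio, and an even split, ratio one, is the zero of its scale.

all flasks: temperature 80 °C
- midnight: substrate 0.20 M; the very flask that is asked about, followed so far
- autumn: substrate 0.13 M; run made earlier
- flask: substrate 0.20 M; time 1.0 h

| run | time / min | target / % |
|---|---|---|
| midnight | 10.0 | 32.3 |
| midnight | 20.0 | 35.9 |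
| midnight | 25.0 | 38.0 |
| midnight | 40.0 | 38.2 |
| autumn | 0.250 | 4.1 |
| autumn | 0.500 | 10.8 |
| autumn | 1.33 | 21.2 |
| autumn | 3.00 | 25.3 |

(scatter of a reading: 0.5 percentage points)

- alpha: at 1.0 h raise the temperature by 15 K, then wait 2.0 h
- eta: at 1.0 h take out 90% of the target then present, then wait 2.0 h
- epsilon: at 1.0 h add substrate, 50.0% of the amount charged, then wait 2.0 h
- delta: change nothing and wait 2.0 h more

- removed target is counted in
- additions bring no volume worth counting
- the earlier runs do not show what temperature does; that part of a forecast is a guess

1. target, in percent of the substrate first charged, at 1.0 h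
2. which option adds most target ("none" when 2 percentage points or less is all one gets) (alpha / eta / epsilon / delta / none)
3. target present, with what was taken out counted in, in percent of the substrate first charged, after alpha
4. target present, with what was taken out counted in, in percent of the substrate first charged, after eta

2. First rung, within minutes: the autumn flask reaches 25.3% target by 3.00 min.
3. Next rung: the midnight flask creeps from 32.3% at 10.0 min to 38.0% at 25.0 min.
4. Last rung: between 25.0 min and 40.0 min the midnight flask moves 0.2 percentage points, less than the scatter of 0.5 points. My reckoning therefore puts 1.0 h at that stall reading.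
5. My own reckoning for eta treats the leftover as a balance partner of target. Taking out 90% of the target banks 34.4%. The remainder then re-shares at the same ratio, which gives 59.4% in total. The wait of 2.0 h is longer than the 25.0 min the first climb took.
6. The forecast says 38.3% (37.6% to 39.2%) for now and names eta as best. It gives alpha 39.5% (33% to 46%) and eta 54% (41% to 61%), which is below my figure, on the ground that “Removing target should therefore restart conversion”.
7. The flask gives 38.3% and alpha as best. Alpha gains 25 points and reaches 63.5%; eta gains 21 points and reaches 59.8%; epsilon gains 21 points; delta gains 1.3 points.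

    substrate → intermediate A (k = 0.00836 s⁻¹, Ea = 100 kJ mol⁻¹)
    substrate ⇌ intermediate B (K = 1.20, k = 0.0174 s⁻¹, Ea = 90.0 kJ mol⁻¹, ΔH = 45.0 kJ mol⁻¹)
    intermediate B ⇌ intermediate C (K = 2.28, k = 7.87 × 10⁻⁴ s⁻¹, Ea = 94.0 kJ mol⁻¹, ΔH = −31.0 kJ mol⁻¹)
    intermediate A → target (k = 0.0809 s⁻¹, Ea = 103 kJ mol⁻¹)
    intermediate C ⇌ intermediate D (K = 2.64, k = 0.00247 s⁻¹, Ea = 106 kJ mol⁻¹, ΔH = −28.0 kJ mol⁻¹)
    substrate + intermediate A → side product (k = 0.00726 M⁻¹ s⁻¹, Ea = 57.0 kJ mol⁻¹)
    substrate ⇌ dormant form (K = 1.14, k = 0.00407 s⁻¹, Ea = 93.0 kJ mol⁻¹, ΔH = −27.0 kJ mol⁻¹)
    target ⇌ isomer of the product (K = 1.40, k = 0.00848 s⁻¹, Ea = 110 kJ mol⁻¹, ΔH = −66.0 kJ mol⁻¹)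
    (constants at 80 °C)

8. The passing of target into isomer of the product holds the asked flask at 38.3% target; the run without that step gives 91.9%. This is thermodynamic control, with a relaxation half-life of 0.795 min, short against 1.0 h. Heat pays in part through the way back to target: without it, alpha's gain is −0.079 points. With the step's −66.0 kJ mol⁻¹, the reckoning puts the leftover ratio after alpha at 0.647, hence 60.7% target, against 63.5%.

9. For the repeat at 105 °C the reckoning puts the ratio at 0.366, hence 73.2% target; that flask gives 75.7%.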